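**Retrosynthetic overview**

1. The target is a 5,7-dihydroxyflavone. The last disconnection removes two silyl ethers, one on the ring-B phenol and one on the side-chain carbinol.
2. Ring C (O1, C2, C3, C4, C4a, C8a) lies between a phloroglucinol-type ring A, whose two oxygens ortho to C4a are equivalent, and the ring-B aryl group on C2. It is cut at C4a–C4, C4–C3 and O1–C2 into 2-iodophloroglucinol triacetate, carbon monoxide (C4) and the ring-B arylacetylene (C2, C3).
3. The arylacetylene goes back by Sonogashira coupling to an aryl bromide. Its (R)-carbinol arm comes from one of two equivalent prenyl groups by Shi epoxidation and epoxide-to-allylic-alcohol isomerisation. Both prenyl groups come from o,o'-C-prenylation of 4-bromophenol.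
4. The iodoarene comes from phloroglucinol by mono-iodination and peracetylation.
5. Rings A and B are bought as benzene rings. Ring C is the only ring that is made, in the convergent step.

Key step: step 10

Remark 1: the (R) sense of step 5 is taken from the spiro transition-state model for trisubstituted olefins with the D-fructose-derived Shi ketone; the enantiomeric ketone would give the antipode.
Remark 2: TBS is tert-butyldimethylsilyl; any loss of the aryl silyl ether under the amine base of step 10 is of no consequence, because step 11 removes both silyl groups.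

**Route**

Step 1
Reactants: 1 phloroglucinol
Product: 2 2-iodobenzene-1,3,5-triol
Conditions: I2 (1.0 equiv), NaHCO3 (1.1 equiv), THF/H2O 1:1, 0 °C; crude product used at once
Reagents that add atoms: iodine, II
Why: Electrophilic aromatic iodination of a very electron-rich arene whose three CH positions are equivalent, so one equivalent of iodine should give a single mono-iodide.

Step 2
Reactants: 2 2-iodobenzene-1,3,5-triol
Product: 3 2-iodobenzene-1,3,5-triyl triacetate
Conditions: Ac2O (4 equiv), pyridine, DMAP (cat.), CH2Cl2, 0 °C to rt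
Reagents that add atoms: acetic anhydride, CC(=O)OC(C)=O
Why: DMAP-catalysed O-acetylation (nucleophilic acyl substitution) caps the three phenols, which stabilises the labile iodotriol and makes the C–I bond easier for palladium to insert into later.

Step 3
Reactants: 4 4-bromophenol; 5 prenyl bromide (two equivalents are incorporated)
Product: 6 4-bromo-2,6-bis(3-methylbut-2-en-1-yl)phenol
Conditions: 5 (3 equiv, in portions), 2 M aq. NaOH, rt
Reagents that add atoms: none
Why: Ortho-C-allylation of an ambident phenoxide: in water the oxygen is shielded by hydrogen bonding, so the allylic bromide is taken up at the ring carbons, and with the para position blocked by bromine both ortho positions should be prenylated.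

Step 4
Reactants: 6 4-bromo-2,6-bis(3-methylbut-2-en-1-yl)phenol
Product: 7 [4-bromo-2,6-bis(3-methylbut-2-en-1-yl)phenoxy](tert-butyl)dimethylsilane
Conditions: TBSCl, imidazole, DMAP (cat.), DMF, 40 °C
Reagents that add atoms: tert-butyldimethylsilyl chloride, CC(C)(C)[Si](C)(C)Cl
Why: Silyl ether formation (TBSCl/imidazole) masks the phenol, which would otherwise open the epoxide of step 5 to a dihydrobenzofuran or chroman.

Step 5
Reactants: 7 [4-bromo-2,6-bis(3-methylbut-2-en-1-yl)phenoxy](tert-butyl)dimethylsilane
Product: 8 tert-butyl{4-bromo-2-{[(2R)-3,3-dimethyloxiran-2-yl]methyl}-6-(3-methylbut-2-en-1-yl)phenoxy}dimethylsilane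
Conditions: D-fructose-derived Shi ketone (0.3 equiv), Oxone (ca. 0.7 equiv) and K2CO3 added slowly side by side, Bu4NHSO4 (cat.), MeCN/DMM, aq. Na2B4O7–Na2EDTA buffer (pH ca. 10.5), 0 °C; stopped when about half of the C=C groups are consumed; 7 recovered and recycled
Reagents that add atoms: potassium peroxymonosulfate (active component of Oxone), [K+].[O-]S(=O)(=O)OO
Why: Shi asymmetric epoxidation: the chiral dioxirane transfers oxygen to one face of the trisubstituted C=C through a spiro transition state, which should set the new stereocentre as (R); the two prenyl groups are equivalent, so only one mono-epoxide can form, and the oxidant is limited to hold back the bis-epoxide.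

Step 6
Reactants: 8 tert-butyl{4-bromo-2-{[(2R)-3,3-dimethyloxiran-2-yl]methyl}-6-(3-methylbut-2-en-1-yl)phenoxy}dimethylsilane
Product: 9 (2R)-1-{5-bromo-2-[(tert-butyldimethylsilyl)oxy]-3-(3-methylbut-2-en-1-yl)phenyl}-3-methylbut-3-en-2-ol
Conditions: Et2Al(TMP) (3 equiv, from LiTMP and Et2AlCl), toluene, 0 °C; aq. Rochelle salt work-up
Reagents that add atoms: none
Why: Aluminium amide isomerisation of an epoxide to an allylic alcohol (Yamamoto-type syn-β-elimination): a methyl proton is removed while the tertiary C–O bond breaks, so the C–O bond at the stereocentre is untouched and the (R) configuration is kept.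

Step 7
Reactants: 9 (2R)-1-{5-bromo-2-[(tert-butyldimethylsilyl)oxy]-3-(3-methylbut-2-en-1-yl)phenyl}-3-methylbut-3-en-2-ol
Product: 10 bis-silyl ether of 9: {[(2R)-1-{5-bromo-2-[(tert-butyldimethylsilyl)oxy]-3-(3-methylbut-2-en-1-yl)phenyl}-3-methylbut-3-en-2-yl]oxy}(tert-butyl)dimethylsilane
Conditions: TBSCl, imidazole, DMF, rt
Reagents that add atoms: tert-butyldimethylsilyl chloride, CC(C)(C)[Si](C)(C)Cl
Why: Standard silylation of the secondary allylic alcohol at oxygen, which leaves the stereocentre alone and keeps the carbinol from capturing an aroyl–palladium species in step 10.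

Step 8
Reactants: 10 bis-silyl ether aryl bromide; 11 trimethylsilylacetylene
Product: 12 analogue of 10 in which bromine is replaced by a 2-(trimethylsilyl)ethynyl group
Conditions: Pd(PhCN)2Cl2 (3 mol%), [HP(t-Bu)3]BF4 (6 mol%), CuI (2 mol%), i-Pr2NH, dioxane, rt
Reagents that add atoms: none
Why: Sonogashira coupling; the bulky electron-rich phosphine lets the electron-rich but unhindered aryl bromide react at room temperature, where the silyl ethers and both alkenes are inert.

Step 9
Reactants: 12 trimethylsilyl-capped arylacetylene
Product: 13 terminal arylacetylene: ring-B alkyne carrying the aryl O-TBS group, the prenyl arm and the (2R)-2-(TBS-oxy)-3-methylbut-3-en-1-yl arm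
Conditions: K2CO3 (0.3 equiv), MeOH/THF 1:1, 0 °C
Reagents that add atoms: none
Why: Base-catalysed methanolysis of the C(sp)–Si bond (protiodesilylation) should be much faster than cleavage of the di-ortho-substituted aryl silyl ether or the secondary silyl ether.

Step 10
Reactants: 3 2-iodobenzene-1,3,5-triyl triacetate (1.3 equiv); 13 terminal arylacetylene; 14 carbon monoxide
Product: 17 bis-silylated 5,7-dihydroxyflavone (ring-B aryl O-TBS; (2R)-carbinol O-TBS), via ynone triacetate 15 (not isolated), via enaminone 16 (not isolated)
Conditions: PdCl2(PPh3)2 (5 mol%), dppp (5 mol%), thiourea (5 mol%), CO (1 atm), Et2NH, DBU (2 equiv), 40 °C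
Reagents that add atoms: diethylamine, CCNCC (carried only by intermediate 16; none of its atoms stays in 17)
Why: Oxidative addition of Pd(0) into the C–I bond of 3, CO insertion to the aroyl–palladium species and alkynyl transfer from 13 with reductive elimination should give ynone 15 (carbonylative Sonogashira coupling), forming C4a–C4 and C4–C3. Diethylamine then removes the aryl acetates by aminolysis and adds to the ynone to give enaminone 16, and a phenol oxygen ortho to the ketone attacks C2 and expels the amine, forming O1–C2 and closing ring C by a 6-endo addition–elimination; the closest known reaction type is the palladium-catalysed carbonylative annulation of o-iodophenol acetates with terminal alkynes to flavones in a secondary amine. No stereocentre is formed, and the (R)-carbinol silyl ether is a spectator because the conditions are not acidic and do not ionise an allylic silyl ether. The step needs carbonylative over direct alkynylation, which the CO atmosphere, the bidentate phosphine and the two ortho substituents (they slow direct coupling at the crowded aryl–palladium centre but not CO insertion) should secure. It also needs six- over five-membered closure, which the enaminone relay secures because the amine-bearing carbon is the only electrophilic site left, so the aurone cannot form. Regiochemistry on ring A does not arise, because the two oxygens flanking C4a are equivalent.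

Step 11
Reactants: 17 bis-silylated 5,7-dihydroxyflavone
Product: 18 5,7-dihydroxy-2-{4-hydroxy-3-[(2R)-2-hydroxy-3-methylbut-3-en-1-yl]-5-(3-methylbut-2-en-1-yl)phenyl}-4H-chromen-4-one (target)
Conditions: TBAF (3 equiv), AcOH (3 equiv), THF, 0 °C to rt
Reagents that add atoms: none
Why: Fluoride-driven cleavage of both Si–O bonds (TBAF desilylation), buffered with acetic acid so the polyphenol is not held under strongly basic conditions, should free the phenol and the carbinol without touching the stereocentre or the two alkenes.

**Compound list**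

1 | phloroglucinol (benzene-1,3,5-triol) | Oc1cc(O)cc(O)c1 | starting material
2 | 2-iodobenzene-1,3,5-triol | Oc1cc(O)c(I)c(O)c1 | intermediate
3 | 2-iodobenzene-1,3,5-triyl triacetate | CC(=O)Oc1cc(OC(C)=O)c(I)c(OC(C)=O)c1 | intermediate
4 | 4-bromophenol | Oc1ccc(Br)cc1 | starting material
5 | prenyl bromide (1-bromo-3-methylbut-2-ene) | CC(C)=CCBr | starting material
6 | 4-bromo-2,6-bis(3-methylbut-2-en-1-yl)phenol | CC(C)=CCc1cc(Br)cc(CC=C(C)C)c1O | intermediate
7 | [4-bromo-2,6-bis(3-methylbut-2-en-1-yl)phenoxy](tert-butyl)dimethylsilane | CC(C)=CCc1cc(Br)cc(CC=C(C)C)c1O[Si](C)(C)C(C)(C)C | intermediate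
8 | tert-butyl{4-bromo-2-{[(2R)-3,3-dimethyloxiran-2-yl]methyl}-6-(3-methylbut-2-en-1-yl)phenoxy}dimethylsilane | CC1(C)O[C@@H]1Cc1cc(Br)cc(CC=C(C)C)c1O[Si](C)(C)C(C)(C)C | intermediate
9 | (2R)-1-{5-bromo-2-[(tert-butyldimethylsilyl)oxy]-3-(3-methylbut-2-en-1-yl)phenyl}-3-methylbut-3-en-2-ol | C=C(C)[C@H](O)Cc1cc(Br)cc(CC=C(C)C)c1O[Si](C)(C)C(C)(C)C | intermediate
10 | {[(2R)-1-{5-bromo-2-[(tert-butyldimethylsilyl)oxy]-3-(3-methylbut-2-en-1-yl)phenyl}-3-methylbut-3-en-2-yl]oxy}(tert-butyl)dimethylsilane | C=C(C)[C@H](O[Si](C)(C)C(C)(C)C)Cc1cc(Br)cc(CC=C(C)C)c1O[Si](C)(C)C(C)(C)C | intermediate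
11 | trimethylsilylacetylene | C#C[Si](C)(C)C | starting material
12 | analogue of 10 with 2-(trimethylsilyl)ethynyl in place of bromine | C=C(C)[C@H](O[Si](C)(C)C(C)(C)C)Cc1cc(C#C[Si](C)(C)C)cc(CC=C(C)C)c1O[Si](C)(C)C(C)(C)C | intermediate
13 | analogue of 10 with ethynyl in place of bromine (ring-B terminal alkyne) | C=C(C)[C@H](O[Si](C)(C)C(C)(C)C)Cc1cc(C#C)cc(CC=C(C)C)c1O[Si](C)(C)C(C)(C)C | intermediate
14 | carbon monoxide | [C-]#[O+] | starting material
15 | 1-(2,4,6-triacetoxyphenyl)-3-aryl-prop-2-yn-1-one (aryl = ring B of 13) | C=C(C)[C@H](O[Si](C)(C)C(C)(C)C)Cc1cc(C#CC(=O)c2c(OC(C)=O)cc(OC(C)=O)cc2OC(C)=O)cc(CC=C(C)C)c1O[Si](C)(C)C(C)(C)C | intermediate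
16 | (E)-3-aryl-3-(diethylamino)-1-(2,4,6-trihydroxyphenyl)prop-2-en-1-one (aryl = ring B of 13) | C=C(C)[C@H](O[Si](C)(C)C(C)(C)C)Cc1cc(/C(=C\C(=O)c2c(O)cc(O)cc2O)N(CC)CC)cc(CC=C(C)C)c1O[Si](C)(C)C(C)(C)C | intermediate
17 | 2-{4-[(tert-butyldimethylsilyl)oxy]-3-{(2R)-2-[(tert-butyldimethylsilyl)oxy]-3-methylbut-3-en-1-yl}-5-(3-methylbut-2-en-1-yl)phenyl}-5,7-dihydroxy-4H-chromen-4-one | C=C(C)[C@H](O[Si](C)(C)C(C)(C)C)Cc1cc(-c2cc(=O)c3c(O)cc(O)cc3o2)cc(CC=C(C)C)c1O[Si](C)(C)C(C)(C)C | intermediate
18 | 5,7-dihydroxy-2-{4-hydroxy-3-[(2R)-2-hydroxy-3-methylbut-3-en-1-yl]-5-(3-methylbut-2-en-1-yl)phenyl}-4H-chromen-4-one | C=C(C)[C@H](O)Cc1cc(-c2cc(=O)c3c(O)cc(O)cc3o2)cc(CC=C(C)C)c1O | target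

**Step count and risks**

Total step count: 11. Longest linear sequence: 9 steps (4 to 18, steps 3 to 11); the ring-A branch has 2 steps before the convergent step.

Steps most likely to fail:

1. Step 10. The amine may strip the acetates before palladium has inserted into the crowded C–I bond, leaving an electron-rich iodotriol that loses iodine by reduction instead of being carbonylated. The aroyl–palladium species may also be captured by diethylamine to give an amide, or the alkyne may couple without taking up CO. The fallback sets out from alkyne 13 and returns at 17. Commercial 2,4,6-trihydroxybenzoic acid (O=C(O)c1c(O)cc(O)cc1O) is peracetylated (Ac2O, pyridine, 0 °C) to 2,4,6-triacetoxybenzoic acid F1, which oxalyl chloride and catalytic DMF convert into 2,4,6-triacetoxybenzoyl chloride F2. Acyl Sonogashira coupling of F2 with 13 (PdCl2(PPh3)2, CuI, Et3N, THF, rt) should give ynone 15, now as an isolated compound. Treating 15 with Et2NH and DBU at 40 °C should then give 17 through enaminone 16. The C4–C3 bond comes from an acid chloride here, so neither CO insertion nor oxidative addition at a hindered iodide is needed.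

2. Step 5. The second, equivalent prenyl group is epoxidised at a similar rate, so the reaction gives a statistical mixture of unchanged diene, mono-epoxide and bis-epoxide, and background epoxidation by uncatalysed Oxone would lower the facial selectivity. The fallback sets out from 4 and returns at 10, and it tells the two arms apart from the start.
   - O-Allylation of 4 (allyl bromide, K2CO3, acetone) gives 1-bromo-4-(prop-2-en-1-yloxy)benzene F3.
   - Claisen rearrangement (N,N-diethylaniline, 190 °C) gives 4-bromo-2-(prop-2-en-1-yl)phenol F4.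
   - C-Prenylation at the one free ortho position (NaH, toluene, 5) gives 4-bromo-2-(3-methylbut-2-en-1-yl)-6-(prop-2-en-1-yl)phenol F5.
   - Silylation (TBSCl, imidazole, DMF) gives the aryl silyl ether F6.
   - Shi epoxidation can now be run to full conversion, because the dioxirane takes the trisubstituted prenyl double bond far faster than the monosubstituted allyl one, and should give the (R)-epoxide F7.
   - Isomerisation with Et2Al(TMP) gives the (R)-allylic alcohol F8, and silylation gives the bis-silyl ether F9.
   - Cross-metathesis of F9 with 2-methylbut-2-ene (Grubbs second-generation catalyst, CH2Cl2, 40 °C) turns the allyl group into a prenyl group and gives 10; the hindered 1,1-disubstituted isopropenyl group should stay out of the metathesis.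

3. Step 3. O-Alkylation, stopping at the mono-prenyl stage and hydrolysis of prenyl bromide all compete with the double ortho-C-alkylation. The fallback sets out from 4 and returns at 6. Iodination at both ortho positions (I2, KI, aq. NaOH) gives 4-bromo-2,6-diiodophenol F10. A twofold Stille coupling with tributyl(3-methylbut-2-en-1-yl)stannane (Pd(PPh3)4, DMF, 80 °C) should then take place at the two C–I bonds, leave the C–Br bond, and give 6.

Further compounds
F1 | step 10 | 2,4,6-triacetoxybenzoic acid | CC(=O)Oc1cc(OC(C)=O)c(C(=O)O)c(OC(C)=O)c1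
F2 | step 10 | 2,4,6-triacetoxybenzoyl chloride | CC(=O)Oc1cc(OC(C)=O)c(C(=O)Cl)c(OC(C)=O)c1
F3 | step 5 | 1-bromo-4-(prop-2-en-1-yloxy)benzene | C=CCOc1ccc(Br)cc1
F4 | step 5 | 4-bromo-2-(prop-2-en-1-yl)phenol | C=CCc1cc(Br)ccc1O
F5 | step 5 | 4-bromo-2-(3-methylbut-2-en-1-yl)-6-(prop-2-en-1-yl)phenol | C=CCc1cc(Br)cc(CC=C(C)C)c1O
F6 | step 5 | [4-bromo-2-(3-methylbut-2-en-1-yl)-6-(prop-2-en-1-yl)phenoxy](tert-butyl)dimethylsilane | C=CCc1cc(Br)cc(CC=C(C)C)c1O[Si](C)(C)C(C)(C)C
F7 | step 5 | tert-butyl{4-bromo-2-{[(2R)-3,3-dimethyloxiran-2-yl]methyl}-6-(prop-2-en-1-yl)phenoxy}dimethylsilane | C=CCc1cc(Br)cc(C[C@H]2OC2(C)C)c1O[Si](C)(C)C(C)(C)C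
F8 | step 5 | (2R)-1-{5-bromo-2-[(tert-butyldimethylsilyl)oxy]-3-(prop-2-en-1-yl)phenyl}-3-methylbut-3-en-2-ol | C=CCc1cc(Br)cc(C[C@@H](O)C(C)=C)c1O[Si](C)(C)C(C)(C)C
F9 | step 5 | {[(2R)-1-{5-bromo-2-[(tert-butyldimethylsilyl)oxy]-3-(prop-2-en-1-yl)phenyl}-3-methylbut-3-en-2-yl]oxy}(tert-butyl)dimethylsilane | C=CCc1cc(Br)cc(C[C@@H](O[Si](C)(C)C(C)(C)C)C(C)=C)c1O[Si](C)(C)C(C)(C)C
F10 | step 3 | 4-bromo-2,6-diiodophenol | Oc1c(I)cc(Br)cc1I
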